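The vessel is closed and stirred: an electrophile either couples with the nucleophile or dimerises, and a solid base dissolves beside them. Amounts below are fractions of the electrophile charge.

electrophile 0.10 M; nucleophile 0.900 equiv; solid base 0.300 equiv; time 1.5 h

    electrophile + nucleophile → acid set free + product (k1 = 0.089 M⁻¹ min⁻¹)
    nucleophile + acid set free ⇌ protonated nucleophile, settled at all times (K2 = 530 M⁻¹)
    acid set free + free base ⇌ salt of the base, settled at all times (K3 = 13 M⁻¹)
    2 electrophile → homo dimer (k4 = 0.11 M⁻¹ min⁻¹)
    acid set free → by-product carried off (k5 = 0.018 min⁻¹)
    solid base ⇌ free base, rate k6*(cs6 - [free base]) while solid is left; crystals form when [free base] > cs6 (cs6 = 0.053 M, k6 = 0.026 min⁻¹)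

- percentages count the electrophile that a species holds: one homo dimer counts as two
- a doubled species enters its step squared and goes two at a time
- solid, in amounts per volume of the solution: solid base
- at the start none of the solid base is in solution
- run time (flask): 1.5 h

- part of the electrophile that has reacted at 1.5 h
- share of the unused nucleophile that is free and not bound as protonated nucleophile, at 1.5 h

Two of us disputed this flask. My colleague froze the nucleophile: the solid base, 0.300 equiv, takes up the acid set free, so the nucleophile stays free at 0.900 equiv and fr lies near 100%. Coupling is then pseudo-first-order at 0.00801 min⁻¹, beside a homo dimer step starting at 0.0220 min⁻¹, and integration gives c of 79.8%.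

I answered with binding strengths. At the start the nucleophile holds acid with a weight of 48, while free base, even with its whole charge dissolved, reaches 0.390, so the acid goes to the nucleophile far more than to the free base, and each product costs close to two nucleophile, one coupled and one protonated. The nucleophile then falls too, and as an estimate I froze its ratio to the electrophile at the charged value instead. That freezes the split, the electrophile sent to homo dimer per electrophile coupled (a selectivity factor), which is the homo dimer rate over the coupling rate at the charged ratio: 2.75. Both losses then run second order in the electrophile fraction on one clock, 2.70, and c is that clock over one plus itself, 73.0%. Product is c over one plus the split, 19.5%, and fr, free over unused nucleophile, comes to 72.4%.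

The forecast takes my side with its own numbers, 75% and 68%, holding that “the dissolved base scavenges little acid”.

The simulation gives 75.4% reacted and 66.8% of the unused nucleophile free in this flask. This flask leaves my colleague's free nucleophile its opening: 93.1% of the unused nucleophile was free at 0.150 h, and 76.8% at 0.750 h.

At 1.50 h this flask reads a split of 2.13, homo dimer 51.3% over product 24.1%, against 2.75 frozen. For the neighbour charged with 0.360 equiv of nucleophile, the frozen split becomes 6.87 and the clock 2.27. That gives c of 69.4%, product 8.82% and fr of 67.5%. The neighbour flask gave 70.2% reacted, 67.5% free, and 10.4% product beside 59.8% homo dimer.

(The rate constants stand for no real mixture; the flask was simulated.)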